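Ring B is made last: the route disconnects C3–C4, C3–CHO and C4–C4a. The feature used is that C3 of ring B carries two one-carbon neighbours at the aldehyde oxidation level, the vinylic C4 and the exocyclic CHO carbon; both can be supplied by DMF as the two equivalent ends of a vinamidinium, so they never need to be distinguished. In one operation the CH2CO2H end of an open-chain acid is formylated twice with loss of CO2, ring A closes onto one arm and hydrolysis leaves the enal. The precursor is a (3S,4R)-4,4-diaryl-3-(acetoxymethyl)butanoic acid whose stereocentres, the future C1 and C2, are set by auxiliary-controlled conjugate addition and alkylation, and whose phenol is masked as a deactivating acetate.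

Key step: step 8

Numbering used: ring B is C1 (guaiacyl-bearing), C2 (CH2OH-bearing), C3 (CHO-bearing), C4 (vinylic CH); ring A is the dimethoxybenzo ring. The target is the 1,2-trans (1S,2R) compound.

Assumption: 3,4-dimethoxyphenylmagnesium bromide (7) is bought as its THF solution; it can equally be made from 4-bromo-1,2-dimethoxybenzene and magnesium.

Remark on stereochemistry: with the (S)-benzyl auxiliary the aryl nucleophile and the acetate arm enter on the same face of the chelated acyl unit. This leads to the 1,2-trans target only if the guaiacyl ring sits on the cinnamoyl part and the veratryl ring (future ring A) is the nucleophile; the opposite pairing would end in the C1 epimer.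

Remark on protecting groups: both hydroxyl groups pass through the key step as acetates, because a hindered primary pivalate would not leave under conditions mild enough for the enal.

Step 1
Reactants: 1 ferulic acid
Product: 3 (E)-3-[4-(tert-butyldimethylsilyloxy)-3-methoxyphenyl]prop-2-enoic acid, via bis-silylated ferulic acid 2 (not isolated)
Conditions: TBSCl (2.3 equiv), imidazole, DMF, rt; then AcOH/THF/H2O, rt
Reagents that add atoms: tert-butyldimethylsilyl chloride, CC(C)(C)[Si](C)(C)Cl
Why: Silyl ether formation on phenol and acid followed by selective hydrolysis of the far more labile silyl ester should leave only the aryl silyl ether, which tolerates the organometallic, enolate and hydride steps ahead.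

Step 2
Reactants: 3 O-silylated ferulic acid; 4 (S)-4-benzyl-1,3-oxazolidin-2-one
Product: 6 (4S)-4-benzyl-3-[(E)-3-[4-(tert-butyldimethylsilyloxy)-3-methoxyphenyl]prop-2-enoyl]-1,3-oxazolidin-2-one, via mixed pivalic anhydride 5 (not isolated)
Conditions: PivCl, Et3N, THF, −20 °C; then 4, LiCl, −20 °C → rt
Reagents that add atoms: none
Why: N-Acylation of the oxazolidinone through a mixed pivalic anhydride under LiCl/Et3N activation should occur at the unhindered cinnamoyl carbonyl and leave the E double bond untouched.

Step 3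
Reactants: 6 cinnamoyl imide; 7 3,4-dimethoxyphenylmagnesium bromide
Product: 9 (4S)-4-benzyl-3-[(3R)-3-[4-(tert-butyldimethylsilyloxy)-3-methoxyphenyl]-3-(3,4-dimethoxyphenyl)propanoyl]-1,3-oxazolidin-2-one, via bromomagnesium enolate 8 (not isolated)
Conditions: 7 (2.5 equiv), CuBr·SMe2 (1.3 equiv), THF/Me2S, −40 → −10 °C; aq. NH4Cl
Reagents that add atoms: none
Why: Copper-mediated conjugate (1,4-) addition of an aryl Grignard reagent to an N-enoyl oxazolidinone: in the magnesium-chelated syn-s-cis conformer the aryl group should add to the β-carbon on the face away from the benzyl group, which sets the diaryl carbon (future C1) as R.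

Step 4
Reactants: 9 diarylpropanoyl imide; 10 tert-butyl bromoacetate
Product: 12 tert-butyl (3S,4R)-3-{[(4S)-4-benzyl-2-oxo-1,3-oxazolidin-3-yl]carbonyl}-4-[4-(tert-butyldimethylsilyloxy)-3-methoxyphenyl]-4-(3,4-dimethoxyphenyl)butanoate, via sodium enolate 11 (not isolated)
Conditions: NaN(SiMe3)2, THF, −78 °C; then 10, −78 → −45 °C
Reagents that add atoms: none
Why: Evans asymmetric alkylation: the chelated sodium (Z)-enolate should take up the reactive α-bromo ester on the face opposite the benzyl group, which sets the new centre (future C2) as S, the arrangement that becomes 1,2-trans after ring closure.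

Step 5
Reactants: 12 alkylated imide
Product: 13 tert-butyl (3S,4R)-4-[4-(tert-butyldimethylsilyloxy)-3-methoxyphenyl]-4-(3,4-dimethoxyphenyl)-3-(hydroxymethyl)butanoate
Conditions: LiBH4, MeOH (1 equiv), THF, 0 °C; aq. NH4Cl
Reagents that add atoms: none
Why: Reductive cleavage of the N-acyl oxazolidinone with LiBH4 should reduce the activated exocyclic imide carbonyl to CH2OH and release auxiliary 4, while the tert-butyl ester is too hindered to be reduced or to lactonise at 0 °C and no stereocentre is touched.

Step 6
Reactants: 13 hydroxy ester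
Product: 15 tert-butyl (3S,4R)-3-(acetoxymethyl)-4-(4-acetoxy-3-methoxyphenyl)-4-(3,4-dimethoxyphenyl)butanoate, via phenol diol 14 (not isolated)
Conditions: Bu4NF, AcOH, THF, 0 °C; then Ac2O, Et3N, DMAP (cat.), 0 °C → rt
Reagents that add atoms: acetic anhydride, CC(=O)OC(C)=O
Why: Fluoride desilylation buffered with AcOH followed by DMAP-catalysed acetylation in the same flask should turn the phenol and the primary alcohol into acetates, which make the pendant ring less nucleophilic, keep both OH groups away from the chloroiminium reagent and can later be removed by mild methanolysis.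

Step 7
Reactants: 15 diacetate tert-butyl ester
Product: 16 (3S,4R)-3-(acetoxymethyl)-4-(4-acetoxy-3-methoxyphenyl)-4-(3,4-dimethoxyphenyl)butanoic acid
Conditions: CF3CO2H/CH2Cl2 (1:4), Et3SiH, 0 °C → rt
Reagents that add atoms: none
Why: Acidolysis of the tert-butyl ester (alkyl–oxygen cleavage via the tert-butyl cation) should free the carboxylic acid while both acetates are inert to anhydrous acid, and Et3SiH reduces the tert-butyl cation before it can alkylate the electron-rich rings.

Step 8
Reactants: 16 diacetate acid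
Product: 19 [(1S,2R)-1-(4-acetoxy-3-methoxyphenyl)-3-formyl-6,7-dimethoxy-1,2-dihydronaphthalen-2-yl]methyl acetate, via vinamidinium salt 17 (not isolated), via cyclic iminium salt 18 (not isolated)
Conditions: POCl3 (4 equiv), DMF, 0 °C, then 16, rt → 70 °C; aq. NaOAc, rt
Reagents that add atoms: N,N-dimethylformamide, CN(C)C=O; water, O
Why: Proposed new method: the chloroiminium reagent from POCl3 and DMF converts the acid into its chloride, whose enol form is formylated at the α-carbon, loss of CO2 gives an enamine that is formylated again to the symmetrical vinamidinium 17 (C3–C4 and C3–CHO bonds), ring A attacks one iminium carbon (C4–C4a), dimethylamine is expelled to give the conjugated iminium 18, and aqueous acetate hydrolyses this to the enal. The closest known reactions are the Vilsmeier–Haack–Arnold conversion of substituted acetic acids into vinamidinium salts and Vilsmeier-type cyclisations of iminium intermediates onto arenes, as in the Meth-Cohn quinoline synthesis. Ring B closes as a six-membered ring by intramolecular electrophilic aromatic substitution, 6-exo-trig with respect to the C=N+ bond. No stereocentre is created, and C1 and C2 stay as set because neither lies α to a carbonyl or iminium carbon at any stage. The step needs regioselectivity between the two aryl groups on C1, secured by the acetoxy group, which makes the pendant ring less nucleophilic than ring A, whose attacking carbon is para to the C7 methoxy group; it also needs α-formylation to outrun direct acylation of ring A by the acid chloride, which an excess of preformed reagent in DMF without a Lewis acid should favour. Because the two arms of 17 are identical, closure onto either one gives the same product.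

Step 9
Reactants: 19 diacetate enal
Product: 20 (1S,2R)-1-(4-hydroxy-3-methoxyphenyl)-2-(hydroxymethyl)-6,7-dimethoxy-1,2-dihydronaphthalene-3-carbaldehyde
Conditions: K2CO3 (1.5 equiv), MeOH, 0 °C, argon; then AcOH to pH 6
Reagents that add atoms: none
Why: Base-catalysed methanolysis of the acetates (Zemplén-type transesterification) should free the phenol and the primary alcohol at 0 °C without lasting change to the enal, since methoxide addition to it is reversible and neither stereocentre carries an acidic hydrogen.

Compound list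
1 | ferulic acid, (E)-3-(4-hydroxy-3-methoxyphenyl)prop-2-enoic acid | COc1cc(/C=C/C(=O)O)ccc1O | starting material
2 | tert-butyldimethylsilyl (E)-3-[4-(tert-butyldimethylsilyloxy)-3-methoxyphenyl]prop-2-enoate | COc1cc(/C=C/C(=O)O[Si](C)(C)C(C)(C)C)ccc1O[Si](C)(C)C(C)(C)C | intermediate
3 | (E)-3-[4-(tert-butyldimethylsilyloxy)-3-methoxyphenyl]prop-2-enoic acid | COc1cc(/C=C/C(=O)O)ccc1O[Si](C)(C)C(C)(C)C | intermediate
4 | (S)-4-benzyl-1,3-oxazolidin-2-one | O=C1OC[C@H](Cc2ccccc2)N1 | starting material
5 | mixed anhydride of 3 and pivalic acid | COc1cc(/C=C/C(=O)OC(=O)C(C)(C)C)ccc1O[Si](C)(C)C(C)(C)C | intermediate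
6 | (4S)-4-benzyl-3-[(E)-3-[4-(tert-butyldimethylsilyloxy)-3-methoxyphenyl]prop-2-enoyl]-1,3-oxazolidin-2-one | COc1cc(/C=C/C(=O)N2[C@@H](Cc3ccccc3)COC2=O)ccc1O[Si](C)(C)C(C)(C)C | intermediate
7 | 3,4-dimethoxyphenylmagnesium bromide | COc1ccc([Mg]Br)cc1OC | starting material
8 | bromomagnesium (Z)-enolate of 9, (3R) at the diaryl carbon, (4S) auxiliary | COc1cc([C@@H](c2ccc(OC)c(OC)c2)/C=C(\O[Mg]Br)N2[C@@H](Cc3ccccc3)COC2=O)ccc1O[Si](C)(C)C(C)(C)C | intermediate
9 | (4S)-4-benzyl-3-[(3R)-3-[4-(tert-butyldimethylsilyloxy)-3-methoxyphenyl]-3-(3,4-dimethoxyphenyl)propanoyl]-1,3-oxazolidin-2-one | COc1cc([C@@H](c2ccc(OC)c(OC)c2)CC(=O)N2[C@@H](Cc3ccccc3)COC2=O)ccc1O[Si](C)(C)C(C)(C)C | intermediate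
10 | tert-butyl bromoacetate | CC(C)(C)OC(=O)CBr | starting material
11 | sodium (Z)-enolate of 9 | COc1cc([C@@H](c2ccc(OC)c(OC)c2)/C=C(\[O-])N2[C@@H](Cc3ccccc3)COC2=O)ccc1O[Si](C)(C)C(C)(C)C.[Na+] | intermediate
12 | tert-butyl (3S,4R)-3-{[(4S)-4-benzyl-2-oxo-1,3-oxazolidin-3-yl]carbonyl}-4-[4-(tert-butyldimethylsilyloxy)-3-methoxyphenyl]-4-(3,4-dimethoxyphenyl)butanoate | COc1cc([C@@H](c2ccc(OC)c(OC)c2)[C@@H](C(=O)N2[C@@H](Cc3ccccc3)COC2=O)CC(=O)OC(C)(C)C)ccc1O[Si](C)(C)C(C)(C)C | intermediate
13 | tert-butyl (3S,4R)-4-[4-(tert-butyldimethylsilyloxy)-3-methoxyphenyl]-4-(3,4-dimethoxyphenyl)-3-(hydroxymethyl)butanoate | COc1cc([C@@H](c2ccc(OC)c(OC)c2)[C@@H](CO)CC(=O)OC(C)(C)C)ccc1O[Si](C)(C)C(C)(C)C | intermediate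
14 | tert-butyl (3S,4S)-4-(3,4-dimethoxyphenyl)-4-(4-hydroxy-3-methoxyphenyl)-3-(hydroxymethyl)butanoate (same spatial arrangement as 13; the descriptor changes with the free phenol) | COc1cc([C@@H](c2ccc(OC)c(OC)c2)[C@@H](CO)CC(=O)OC(C)(C)C)ccc1O | intermediate
15 | tert-butyl (3S,4R)-3-(acetoxymethyl)-4-(4-acetoxy-3-methoxyphenyl)-4-(3,4-dimethoxyphenyl)butanoate | COc1cc([C@@H](c2ccc(OC)c(OC)c2)[C@@H](COC(C)=O)CC(=O)OC(C)(C)C)ccc1OC(C)=O | intermediate
16 | (3S,4R)-3-(acetoxymethyl)-4-(4-acetoxy-3-methoxyphenyl)-4-(3,4-dimethoxyphenyl)butanoic acid | COc1cc([C@@H](c2ccc(OC)c(OC)c2)[C@@H](COC(C)=O)CC(=O)O)ccc1OC(C)=O | intermediate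
17 | acyclic vinamidinium salt: the CH2CO2H group of 16 replaced by C(=CH–NMe2)(CH=NMe2+), both stereocentres as in 16, drawn as the chloride | COc1cc([C@@H](c2ccc(OC)c(OC)c2)[C@@H](COC(C)=O)C(C=[N+](C)C)=CN(C)C)ccc1OC(C)=O.[Cl-] | intermediate
18 | N,N-dimethyliminium salt of aldehyde 19 (ring B closed, C3–CH=NMe2+), drawn as the chloride | COc1cc([C@H]2c3cc(OC)c(OC)cc3C=C(C=[N+](C)C)[C@@H]2COC(C)=O)ccc1OC(C)=O.[Cl-] | intermediate
19 | [(1S,2R)-1-(4-acetoxy-3-methoxyphenyl)-3-formyl-6,7-dimethoxy-1,2-dihydronaphthalen-2-yl]methyl acetate | COc1cc([C@H]2c3cc(OC)c(OC)cc3C=C(C=O)[C@@H]2COC(C)=O)ccc1OC(C)=O | intermediate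
20 | (1S,2R)-1-(4-hydroxy-3-methoxyphenyl)-2-(hydroxymethyl)-6,7-dimethoxy-1,2-dihydronaphthalene-3-carbaldehyde | COc1cc([C@H]2c3cc(OC)c(OC)cc3C=C(C=O)[C@@H]2CO)ccc1O | target

Total step count: 9
Longest linear sequence: 9 steps (1 → 20)

Steps most likely to fail

Step 8 (Proposed new method). Direct Friedel–Crafts acylation of ring A by the activated acid may outrun α-formylation and lead on to chloroformylation of the resulting ketone. The α-formylation of a non-activated alkanoic acid may also stall, or the vinamidinium may be too weak an electrophile to close the ring. The fallback uses known chemistry only and sets out from 16. The acid is cyclised on purpose by Friedel–Crafts acylation ((CF3CO)2O, CH2Cl2, 0 °C → rt) to the tetralone (3S,4S)-3-(acetoxymethyl)-4-(4-acetoxy-3-methoxyphenyl)-6,7-dimethoxy-3,4-dihydronaphthalen-1(2H)-one F1. Vilsmeier–Haack–Arnold chloroformylation of this ketone (POCl3, DMF, 60 °C; aq. NaOAc) should give the β-chloro enal [(1S,2R)-1-(4-acetoxy-3-methoxyphenyl)-4-chloro-3-formyl-6,7-dimethoxy-1,2-dihydronaphthalen-2-yl]methyl acetate F2. Palladium-catalysed formate hydrogenolysis of the activated vinylic C–Cl bond (Pd(OAc)2, PPh3, HCO2H, Et3N, DMF, 60 °C) then replaces chlorine by hydrogen, and the route is rejoined at 19. The same chloro enal is what a run of step 8 would deliver if acylation won, so such material would not be lost.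

Step 3. Facial selectivity under control of the benzyl auxiliary may be insufficient, and 1,4-addition to the electron-rich cinnamoyl acceptor may be slow enough for the Grignard reagent to attack the imide carbonyls. The fallback replaces auxiliary control by catalyst control and sets out from 3. Esterification (Boc2O, DMAP, t-BuOH) gives tert-butyl (E)-3-[4-(tert-butyldimethylsilyloxy)-3-methoxyphenyl]prop-2-enoate F3. Rhodium-catalysed asymmetric 1,4-addition of 3,4-dimethoxyphenylboronic acid (Hayashi–Miyaura reaction; [RhCl(C2H4)2]2, the chiral diene ligand enantiomer that delivers the R product, cat. KOH, dioxane/H2O, 50 °C) should give tert-butyl (3R)-3-[4-(tert-butyldimethylsilyloxy)-3-methoxyphenyl]-3-(3,4-dimethoxyphenyl)propanoate F4. Brief acidolysis (CF3CO2H, CH2Cl2, 0 °C), which the aryl silyl ether should survive, gives (3R)-3-[4-(tert-butyldimethylsilyloxy)-3-methoxyphenyl]-3-(3,4-dimethoxyphenyl)propanoic acid F5. Activation as the mixed pivalic anhydride of F5 F6 (PivCl, Et3N, THF, −20 °C) and N-acylation of 4 (LiCl) rejoin the route at 9.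

Step 5. Hydride may attack the ring carbonyl of the hindered imide and open the oxazolidinone, or the liberated alkoxide may lactonise onto the tert-butyl ester, which may also be reduced. The fallback separates cleavage from reduction and sets out from 12. Hydrolysis with LiOH/H2O2 (THF/H2O, 0 °C), in which hydroperoxide attacks the exocyclic carbonyl even when it is hindered, gives (2S,3R)-2-(2-tert-butoxy-2-oxoethyl)-3-[4-(tert-butyldimethylsilyloxy)-3-methoxyphenyl]-3-(3,4-dimethoxyphenyl)propanoic acid F7. Chemoselective reduction of the free carboxylic acid next to the tert-butyl ester (BH3·SMe2, THF, 0 °C) rejoins the route at 13.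

Further compounds
F1 | step 8 | (3S,4S)-3-(acetoxymethyl)-4-(4-acetoxy-3-methoxyphenyl)-6,7-dimethoxy-3,4-dihydronaphthalen-1(2H)-one | COc1cc([C@H]2c3cc(OC)c(OC)cc3C(=O)C[C@@H]2COC(C)=O)ccc1OC(C)=O
F2 | step 8 | [(1S,2R)-1-(4-acetoxy-3-methoxyphenyl)-4-chloro-3-formyl-6,7-dimethoxy-1,2-dihydronaphthalen-2-yl]methyl acetate | COc1cc([C@H]2c3cc(OC)c(OC)cc3C(Cl)=C(C=O)[C@@H]2COC(C)=O)ccc1OC(C)=O
F3 | step 3 | tert-butyl (E)-3-[4-(tert-butyldimethylsilyloxy)-3-methoxyphenyl]prop-2-enoate | COc1cc(/C=C/C(=O)OC(C)(C)C)ccc1O[Si](C)(C)C(C)(C)C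
F4 | step 3 | tert-butyl (3R)-3-[4-(tert-butyldimethylsilyloxy)-3-methoxyphenyl]-3-(3,4-dimethoxyphenyl)propanoate | COc1cc([C@@H](c2ccc(OC)c(OC)c2)CC(=O)OC(C)(C)C)ccc1O[Si](C)(C)C(C)(C)C
F5 | step 3 | (3R)-3-[4-(tert-butyldimethylsilyloxy)-3-methoxyphenyl]-3-(3,4-dimethoxyphenyl)propanoic acid | COc1cc([C@@H](c2ccc(OC)c(OC)c2)CC(=O)O)ccc1O[Si](C)(C)C(C)(C)C
F6 | step 3 | mixed pivalic anhydride of F5 | COc1cc([C@@H](c2ccc(OC)c(OC)c2)CC(=O)OC(=O)C(C)(C)C)ccc1O[Si](C)(C)C(C)(C)C
F7 | step 5 | (2S,3R)-2-(2-tert-butoxy-2-oxoethyl)-3-[4-(tert-butyldimethylsilyloxy)-3-methoxyphenyl]-3-(3,4-dimethoxyphenyl)propanoic acid | COc1cc([C@@H](c2ccc(OC)c(OC)c2)[C@@H](C(=O)O)CC(=O)OC(C)(C)C)ccc1O[Si](C)(C)C(C)(C)C
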